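Everything rests on reading the γ-lactone (ring D, C7–C8–O9–C10–C11) as a cyclobutanone plus one oxygen atom. A strain-driven Baeyer–Villiger ring expansion inserts O9 between the carbonyl carbon C10 and the methine C8 that later flanks the enone carbonyl, closing ring D with retention at C8. The precursor is a cage cyclobutanone (C7–C8–C10–C11) that an intramolecular keteniminium–styrene [2+2] cycloaddition assembles together with seven-membered ring C and three stereocentres in one operation. The only preset stereocentre, quaternary C12, comes from a CBS reduction relayed by a [2,3]-Wittig–Still rearrangement; allylic oxidation and arene dibromination complete the synthesis.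

Key step: step 11

Atom labels used throughout: ring A = arene; C7 = benzylic methine; C8 = oxygen-bearing methine; O9 = lactone ring oxygen; C10 = lactone carbonyl carbon; C11 = methine next to C10; C12 = methyl-bearing quaternary carbon; C13=C14 = ring alkene; C15 = ketone carbon; C16 = C(CH3)2; ring B = C7–C11–C12–C16 plus two ring A carbons; ring C = C7–C8–C15–C14–C13–C12–C11; ring D = C7–C8–O9–C10–C11. In these labels the target is (7S,8S,11R,12R).

Assumption: in the CBS reduction (step 4) the fused aryl flank is taken as the large group, as in 1-tetralone, so that the (R)-catalyst gives the (1S)-alcohol; if the sense proves opposite, the (S)-catalyst is used.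

Step 1
Reactants: 1 ethylbenzene; 2 5,5-dimethyldihydrofuran-2(3H)-one
Product: 4 7-ethyl-4,4-dimethyl-3,4-dihydronaphthalen-1(2H)-one, via 4-(4-ethylphenyl)-4-methylpentanoic acid 3 (not isolated)
Conditions: AlCl3 (2.5 equiv), ethylbenzene (solvent), 0 to 50 °C; aq. HCl work-up
Reagents that add atoms: none
Why: Tandem Friedel–Crafts alkylation/acylation, in which the tertiary cation from the lactone alkylates para to ethyl and the acylium then closes ring B ortho to the new tert-alkyl group, placing ethyl para to the C16-bearing carbon.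

Step 2
Reactants: 4 7-ethyl-4,4-dimethyl-3,4-dihydronaphthalen-1(2H)-one
Product: 5 7-ethyl-4,4-dimethylnaphthalen-1(4H)-one
Conditions: Pd(O2CCF3)2 (5 mol %), DMSO (10 mol %), O2 (1 atm), AcOH, 80 °C
Reagents that add atoms: none
Why: Aerobic palladium-catalysed α,β-dehydrogenation of the ketone (palladium enolate, β-hydride elimination), with quaternary C16 blocking aromatisation to a naphthol.

Step 3
Reactants: 5 7-ethyl-4,4-dimethylnaphthalen-1(4H)-one
Product: 8 7-ethyl-3,4,4-trimethylnaphthalen-1(4H)-one, via lithium enolate 6 (not isolated), via sulfilimine adduct 7 (not isolated)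
Conditions: Me2CuLi (from MeLi and CuI), Et2O, −78 to 0 °C; then PhS(Cl)=N-t-Bu, THF, −78 °C to rt
Reagents that add atoms: lithium dimethylcuprate, [Li+].C[Cu-]C
Why: Gilman conjugate addition places the methyl on C12, and one-pot dehydrogenation of the lithium enolate with N-tert-butylbenzenesulfinimidoyl chloride (α-sulfenylation, syn-elimination of the sulfenamide) restores the enone, erasing the racemic centre of 6 and 7.

Step 4
Reactants: 8 7-ethyl-3,4,4-trimethylnaphthalen-1(4H)-one
Product: 9 (1S)-7-ethyl-3,4,4-trimethyl-1,4-dihydronaphthalen-1-ol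
Conditions: (R)-2-methyl-CBS-oxazaborolidine (10 mol %), BH3·SMe2, THF, −20 °C; MeOH, then aqueous work-up
Reagents that add atoms: none
Why: CBS reduction, in which the catalyst distinguishes the fused aryl flank (large) from the vinylic CH flank (small) and delivers hydride to one carbonyl face to set the C7 carbinol as (S), the hindered trisubstituted alkene being left alone.

Step 5
Reactants: 9 (1S)-7-ethyl-3,4,4-trimethyl-1,4-dihydronaphthalen-1-ol
Product: 10 tributyl({[(1S)-7-ethyl-3,4,4-trimethyl-1,4-dihydronaphthalen-1-yl]oxy}methyl)stannane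
Conditions: KH, THF, 0 °C; then Bu3SnCH2I, 18-crown-6 (cat.), rt
Reagents that add atoms: tributyl(iodomethyl)stannane, CCCC[Sn](CCCC)(CCCC)CI
Why: Williamson etherification of the potassium alkoxide with the primary iodide, which does not touch the C7 stereocentre.

Step 6
Reactants: 10 tributyl({[(1S)-7-ethyl-3,4,4-trimethyl-1,4-dihydronaphthalen-1-yl]oxy}methyl)stannane
Product: 12 [(2R)-6-ethyl-1,1,2-trimethyl-1,2-dihydronaphthalen-2-yl]methanol, via lithiomethyl ether 11 (not isolated)
Conditions: n-BuLi, THF, −78 °C; then H2O
Reagents that add atoms: none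
Why: Tin–lithium exchange and [2,3]-Wittig–Still rearrangement through a five-membered envelope transition state deliver the CH2O unit suprafacially from the C7 oxygen to C12, relaying the (S)-carbinol into the (R)-quaternary centre next to C16 and unveiling the C7=C11 styrene.

Step 7
Reactants: 12 [(2R)-6-ethyl-1,1,2-trimethyl-1,2-dihydronaphthalen-2-yl]methanol
Product: 13 (2R)-6-ethyl-1,1,2-trimethyl-1,2-dihydronaphthalene-2-carbaldehyde
Conditions: Dess–Martin periodinane, CH2Cl2, rt
Reagents that add atoms: none
Why: Dess–Martin oxidation of the neopentyl primary alcohol to an aldehyde that has no α-hydrogen, so C12 cannot epimerise.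

Step 8
Reactants: 13 (2R)-6-ethyl-1,1,2-trimethyl-1,2-dihydronaphthalene-2-carbaldehyde; 14 (3-carboxypropyl)triphenylphosphonium bromide
Product: 16 (4Z)-5-[(2R)-6-ethyl-1,1,2-trimethyl-1,2-dihydronaphthalen-2-yl]pent-4-enoic acid, via ylide carboxylate 15 (not isolated)
Conditions: 14, NaN(SiMe3)2 (2.1 equiv), THF, 0 °C; then 13, −78 °C to rt; aq. HCl
Reagents that add atoms: none
Why: Wittig olefination with a non-stabilised ylide under lithium-free conditions gives the (Z)-C13=C14 alkene, the geometry that ring C requires.

Step 9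
Reactants: 16 (4Z)-5-[(2R)-6-ethyl-1,1,2-trimethyl-1,2-dihydronaphthalen-2-yl]pent-4-enoic acid
Product: 18 1-{(4Z)-5-[(2R)-6-ethyl-1,1,2-trimethyl-1,2-dihydronaphthalen-2-yl]pent-4-enoyl}pyrrolidine, via acyl imidazole 17 (not isolated)
Conditions: 1,1′-carbonyldiimidazole, THF, rt; then pyrrolidine
Reagents that add atoms: pyrrolidine, C1CCNC1
Why: Amide formation through the acyl imidazole provides the tertiary amide needed as keteniminium precursor.

Step 10
Reactants: 18 1-{(4Z)-5-[(2R)-6-ethyl-1,1,2-trimethyl-1,2-dihydronaphthalen-2-yl]pent-4-enoyl}pyrrolidine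
Product: 21 cage cyclobutanone (7S,8R,11R,12R), via keteniminium triflate 19 (not isolated), via cyclobutaniminium triflate 20 (not isolated)
Conditions: Tf2O, 2,4,6-collidine, ClCH2CH2Cl, 0 to 80 °C; then H2O, 60 °C
Reagents that add atoms: water, O
Why: Intramolecular keteniminium–alkene [2+2] cycloaddition, in which electrophilic C10 bonds to C11 to give the benzylic cation at C7 that the enamine carbon C8 captures, closing ring C and the cyclobutane on the face of ring B that carries the C12 chain so that C7, C8 and C11 are dictated by C12, before hydrolysis of the iminium to the ketone.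

Step 11
Reactants: 21 cage cyclobutanone (7S,8R,11R,12R)
Product: 23 lactone (7S,8R,11R,12R) with C15 still CH2, via Criegee perhydrate 22 (not isolated)
Conditions: 30% aq. H2O2, AcOH, 0 °C to rt
Reagents that add atoms: hydrogen peroxide, OO
Why: H2O2 adds to the strained carbonyl C10 from the exo face (the face carrying the three cyclobutane hydrogens) to give the Criegee perhydrate 22, and acid-assisted 1,2-shift of C8 from C10 to the proximal peroxide oxygen with loss of water forms the O9–C8 bond. The closest known reaction type is the Baeyer–Villiger oxidation of fused cyclobutanones to γ-butyrolactones with H2O2 in acetic acid in the presence of a ring alkene. Ring D is closed by ring expansion of the four-membered ketone to the five-membered lactone (1,2-alkyl shift from carbon to oxygen), driven by release of cyclobutanone strain, while rings A, B and C are untouched. No stereocentre is created: C8 migrates with retention, so the configuration fixed by the cage in step 10 is carried into the lactone. The step needs migration of C8 and not of C11 (both are methines of similar intrinsic aptitude) and oxidation of the ketone and not of the C13=C14 alkene. The hindered alkene is unreactive toward the nucleophilic H2O2/AcOH system, and C8 is expected to migrate because it lies in the flexible four-carbon bridge next to CH2-15 and can follow the exo peroxide, whereas C11 is the neopentylic one-carbon bridge locked between C7 and quaternary C12.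

Step 12
Reactants: 23 lactone (7S,8R,11R,12R)
Product: 24 didebromo-salimabromide (7S,8S,11R,12R)
Conditions: Rh2(cap)4 (dirhodium tetracaprolactamate, 1 mol %), t-BuOOH (70% aq., 5 equiv), K2CO3 (0.5 equiv), CH2Cl2, rt
Reagents that add atoms: tert-butyl hydroperoxide, CC(C)(C)OO
Why: Radical allylic C–H oxidation at C15, the only allylic CH2 because C12 is quaternary, with the allyl radical oxygenated at its less hindered terminus and the mixed peroxide collapsing to the enone.

Step 13
Reactants: 24 didebromo-salimabromide
Product: 26 salimabromide (7S,8S,11R,12R), via monobromide 25 (not isolated)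
Conditions: Br2 (2.5 equiv), AgO2CCF3 (2.5 equiv), CF3CO2H, 0 °C to rt, dark
Reagents that add atoms: bromine, BrBr
Why: Silver-assisted electrophilic aromatic bromination at the two ring A positions ortho to ethyl, each activated by two alkyl groups, while the third CH is activated by one and shielded by C16 and the protonated, hindered enone alkene should not react.

Compound list
1 | ethylbenzene | CCc1ccccc1 | starting material
2 | 5,5-dimethyldihydrofuran-2(3H)-one | CC1(C)CCC(=O)O1 | starting material
3 | 4-(4-ethylphenyl)-4-methylpentanoic acid | CCc1ccc(cc1)C(C)(C)CCC(=O)O | intermediate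
4 | 7-ethyl-4,4-dimethyl-3,4-dihydronaphthalen-1(2H)-one | CCc1ccc2c(c1)C(=O)CCC2(C)C | intermediate
5 | 7-ethyl-4,4-dimethylnaphthalen-1(4H)-one | CCc1ccc2c(c1)C(=O)C=CC2(C)C | intermediate
6 | lithium 7-ethyl-3,4,4-trimethyl-3,4-dihydronaphthalen-1-olate (racemic) | CCc1ccc2c(c1)C([O-])=CC(C)C2(C)C.[Li+] | intermediate
7 | 2-(N-tert-butyl-S-phenylsulfinimidoyl)-7-ethyl-3,4,4-trimethyl-3,4-dihydronaphthalen-1(2H)-one (racemic) | CCc1ccc2c(c1)C(=O)C(C(C)C2(C)C)S(=NC(C)(C)C)c1ccccc1 | intermediate
8 | 7-ethyl-3,4,4-trimethylnaphthalen-1(4H)-one | CCc1ccc2c(c1)C(=O)C=C(C)C2(C)C | intermediate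
9 | (1S)-7-ethyl-3,4,4-trimethyl-1,4-dihydronaphthalen-1-ol | CCc1ccc2c(c1)[C@@H](O)C=C(C)C2(C)C | intermediate
10 | tributyl({[(1S)-7-ethyl-3,4,4-trimethyl-1,4-dihydronaphthalen-1-yl]oxy}methyl)stannane | CCc1ccc2c(c1)[C@@H](OC[Sn](CCCC)(CCCC)CCCC)C=C(C)C2(C)C | intermediate
11 | {[(1S)-7-ethyl-3,4,4-trimethyl-1,4-dihydronaphthalen-1-yl]oxy}methyllithium | CCc1ccc2c(c1)[C@@H](OC[Li])C=C(C)C2(C)C | intermediate
12 | [(2R)-6-ethyl-1,1,2-trimethyl-1,2-dihydronaphthalen-2-yl]methanol | CCc1ccc2c(c1)C=C[C@@](C)(CO)C2(C)C | intermediate
13 | (2R)-6-ethyl-1,1,2-trimethyl-1,2-dihydronaphthalene-2-carbaldehyde | CCc1ccc2c(c1)C=C[C@@](C)(C=O)C2(C)C | intermediate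
14 | (3-carboxypropyl)triphenylphosphonium bromide | OC(=O)CCC[P+](c1ccccc1)(c1ccccc1)c1ccccc1.[Br-] | starting material
15 | sodium 4-(triphenylphosphoranylidene)butanoate | [Na+].[O-]C(=O)CCC=P(c1ccccc1)(c1ccccc1)c1ccccc1 | intermediate
16 | (4Z)-5-[(2R)-6-ethyl-1,1,2-trimethyl-1,2-dihydronaphthalen-2-yl]pent-4-enoic acid | CCc1ccc2c(c1)C=C[C@@](C)(/C=C\CCC(=O)O)C2(C)C | intermediate
17 | 1-{(4Z)-5-[(2R)-6-ethyl-1,1,2-trimethyl-1,2-dihydronaphthalen-2-yl]pent-4-enoyl}-1H-imidazole | CCc1ccc2c(c1)C=C[C@@](C)(/C=C\CCC(=O)n1ccnc1)C2(C)C | intermediate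
18 | 1-{(4Z)-5-[(2R)-6-ethyl-1,1,2-trimethyl-1,2-dihydronaphthalen-2-yl]pent-4-enoyl}pyrrolidine | CCc1ccc2c(c1)C=C[C@@](C)(/C=C\CCC(=O)N1CCCC1)C2(C)C | intermediate
19 | 1-{(4Z)-5-[(2R)-6-ethyl-1,1,2-trimethyl-1,2-dihydronaphthalen-2-yl]penta-1,4-dien-1-ylidene}pyrrolidin-1-ium triflate (keteniminium, C8=C10=N) | CCc1ccc2c(c1)C=C[C@@](C)(/C=C\CC=C=[N+]1CCCC1)C2(C)C.[O-]S(=O)(=O)C(F)(F)F | intermediate
20 | pyrrolidinium (C10=N) iminium triflate of cyclobutanone 21, same cage and configuration | CCc1ccc2c(c1)[C@H]1[C@@H]3C(=[N+]4CCCC4)[C@H]1[C@@](C)(C=CC3)C2(C)C.[O-]S(=O)(=O)C(F)(F)F | intermediate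
21 | cage cyclobutanone (7S,8R,11R,12R): cyclobutanone C7–C8–C10(=O)–C11 cis-fused to ring B along C7–C11 and bridged from C8 to C12 by C15H2–C14H=C13H; CH3 on C12, two CH3 on C16, ethyl on ring A para to the C16-bearing carbon | CCc1ccc2c(c1)[C@H]1[C@@H]3C(=O)[C@H]1[C@@](C)(C=CC3)C2(C)C | intermediate
22 | Criegee perhydrate of 21: C10 bears OH (endo) and OOH (exo) | CCc1ccc2c(c1)[C@H]1[C@@H]3[C@](O)(OO)[C@H]1[C@@](C)(C=CC3)C2(C)C | intermediate
23 | lactone (7S,8R,11R,12R): as the target but without bromine and with C15 as CH2 | CCc1ccc2c(c1)[C@H]1[C@@H]3OC(=O)[C@H]1[C@@](C)(C=CC3)C2(C)C | intermediate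
24 | didebromo-salimabromide (7S,8S,11R,12R) | CCc1ccc2c(c1)[C@H]1[C@@H]3OC(=O)[C@H]1[C@@](C)(C=CC3=O)C2(C)C | intermediate
25 | monobromide: 24 with Br on the ring A carbon ortho to ethyl and para to the C7-bearing carbon | CCc1c(Br)cc2c(c1)[C@H]1[C@@H]3OC(=O)[C@H]1[C@@](C)(C=CC3=O)C2(C)C | intermediate
26 | salimabromide (7S,8S,11R,12R) | CCc1c(Br)cc2c(c1Br)[C@H]1[C@@H]3OC(=O)[C@H]1[C@@](C)(C=CC3=O)C2(C)C | target

Total step count: 13. Longest linear sequence: 13 steps (1 and 2 to 26; phosphonium salt 14 is purchased).

Steps most likely to fail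

1. Step 11 (Baeyer–Villiger). What may go wrong: the Criegee adduct may rearrange by migration of C11 instead of C8, since both are methines of similar intrinsic aptitude, or peracid formed in the medium may epoxidise the C13=C14 alkene. Fallback, setting out from 21 and returning at 24: allylic C–H oxidation of 21 at C15 (t-BuOOH, Rh2(cap)4) gives the 15-oxo derivative of 21, the 2-acylcyclobutanone F1. Hydroxide (LiOH, aq. THF) then adds to the strained carbonyl C10, and retro-Claisen cleavage of C10–C8 toward the cross-conjugated enolate gives the keto acid F2. Oxidative α′-lactonisation of F2 with PhI(OH)OTs (enol, α-iodanyl ketone, intramolecular displacement by the C10 carboxylate) forms O9–C8 and gives 24 directly. The regiochemistry is fixed there, because C8 is the only enolisable position of the enone and the only carbon the carboxylate can reach.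

2. Step 10 (keteniminium [2+2]). What may go wrong: the cationic keteniminium may be diverted before ring C closes (attack on the C13=C14 alkene, oligomerisation, proton loss), or acid liberated in the medium may isomerise the styrene. Fallback, setting out from 16 and returning at 21: oxalyl chloride converts 16 into the acid chloride F3; slow addition to Et3N in refluxing toluene generates the neutral ketene F4, which should undergo a thermal concerted [2+2] cycloaddition with the C7=C11 styrene to give 21 without cationic intermediates.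

3. Step 12 (allylic oxidation). What may go wrong: hydrogen abstraction at the benzylic CH2 of the ethyl group may compete with C15, or oxygenation may occur at the transposed terminus C13.

Further compounds
F1 | step 11 | 15-oxo derivative of cyclobutanone 21 (2-acylcyclobutanone, ketones at C10 and C15, cage configuration as in 21) | CCc1ccc2c(c1)[C@H]1[C@@H]3C(=O)[C@H]1[C@@](C)(C=CC3=O)C2(C)C
F2 | step 11 | keto acid (7S,11R,12R): rings A, B and C of 24 with C8 as CH2 and CO2H on C11 | CCc1ccc2c(c1)[C@H]1CC(=O)C=C[C@](C)([C@@H]1C(=O)O)C2(C)C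
F3 | step 10 | (4Z)-5-[(2R)-6-ethyl-1,1,2-trimethyl-1,2-dihydronaphthalen-2-yl]pent-4-enoyl chloride | CCc1ccc2c(c1)C=C[C@@](C)(/C=C\CCC(=O)Cl)C2(C)C
F4 | step 10 | (4Z)-5-[(2R)-6-ethyl-1,1,2-trimethyl-1,2-dihydronaphthalen-2-yl]penta-1,4-dien-1-one (ketene) | CCc1ccc2c(c1)C=C[C@@](C)(/C=C\CC=C=O)C2(C)C
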